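**Strategy.** The route rests on cutting the C7a–C1 bond of the indane (C1 = benzylidene carbon, C2 = resorcinyl-bearing carbon, C3 = guaiacyl-bearing carbon, C3a/C7a = fusion carbons of ring A). That bond sits meta to both ring-A oxygens (on C4 and C6), so a C7a bromide is not deactivated, and it ends in an E-trisubstituted styrene, which is what an aryl–palladium at C7a leaves when it adds across a tethered aryl alkyne. One formate-terminated palladium cyclisation therefore closes the five-membered ring and fixes the E-benzylidene without touching C2 or C3. The precursor is an acyclic, hexabenzylated (3S,4S)-3,4-diaryl-1-arylbut-1-yne carrying the ring-A bromide, made by two catalyst-controlled arylations of an enal.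

Key step: step 9

Remark (numbering): in the acyclic compounds C4 is the future indane C3 and C3 the future indane C2; (3S,4S) in 13 is the arrangement that becomes trans-2,3-diaryl on ring closure, and the propargylic descriptor reads 3R in 10 only because ethynyl ranks below aryl.
Remark (precursor design): the halide is a bromide so that step 8 stays selective for iodide 12, and all six phenols are benzyl ethers (the cyclised product is a hexabenzyl ether), cleaved in one operation orthogonal to the two methyl ethers.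
Assumption: the chiral catalysts in steps 3 and 5 are used as the antipode that delivers aryl to the stated face according to the usual shielding models; the other antipode is taken if a model reaction shows the opposite sense.

Step 1
Reactants: 1 1-bromo-3,5-bis(benzyloxy)benzene
Product: 3 2-bromo-4,6-bis(benzyloxy)benzaldehyde, via aryl iminium chloride 2 (not isolated)
Conditions: POCl3, DMF, 0 °C to 80 °C; then H2O, rt
Reagents that add atoms: N,N-dimethylformamide CN(C)C=O; water O
Why: Vilsmeier–Haack formylation should go to C2 of the arene (para to one benzyloxy group, ortho to the other), by analogy with 1-bromo-3,5-dimethoxybenzene, with the minor C4 isomer removed by crystallisation and water hydrolysing iminium salt 2 to the aldehyde.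

Step 2
Reactants: 3 2-bromo-4,6-bis(benzyloxy)benzaldehyde
Product: 4 (2E)-3-[2-bromo-4,6-bis(benzyloxy)phenyl]prop-2-enal
Conditions: Ph3P=CHCHO, toluene, 90 °C
Reagents that add atoms: (triphenylphosphoranylidene)acetaldehyde O=CC=P(c1ccccc1)(c1ccccc1)c1ccccc1
Why: Wittig olefination with the stabilised formylmethylene ylide should give the E-enal, and the hindered, electron-rich product enal is less electrophilic than 3, which limits a second homologation.

Step 3
Reactants: 4 (2E)-3-[2-bromo-4,6-bis(benzyloxy)phenyl]prop-2-enal; 5 (4-benzyloxy-3-methoxyphenyl)boronic acid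
Product: 6 (3S)-3-[2-bromo-4,6-bis(benzyloxy)phenyl]-3-(4-benzyloxy-3-methoxyphenyl)propanal
Conditions: [Rh(C2H4)2Cl]2 (3 mol%), chiral 2,5-diphenylbicyclo[2.2.2]octa-2,5-diene (antipode for Re-face arylation, 6.6 mol%), KOH (0.5 equiv), MeOH/H2O 10:1, 50 °C
Reagents that add atoms: none
Why: Hayashi–Miyaura conjugate arylation through an aryl complex of monovalent rhodium bound to the chiral diene should add the aryl group to the Re face of C3 of the E-enal and so set the 3S centre under ligand control, the diene ligand favouring 1,4- over 1,2-addition and the aryl bromide being inert to rhodium under these conditions.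

Step 4
Reactants: 7 [3,5-bis(benzyloxy)phenyl]boronic acid
Product: 8 [3,5-bis(benzyloxy)phenyl](2,4,6-trimethylphenyl)iodonium trifluoromethanesulfonate
Conditions: MesI(OAc)2, BF3·OEt2, CH2Cl2, 0 °C to rt; then sat. aq. NaOTf
Reagents that add atoms: (diacetoxyiodo)mesitylene CC(=O)OI(OC(C)=O)c1c(C)cc(C)cc1C; sodium trifluoromethanesulfonate [Na+].[O-]S(=O)(=O)C(F)(F)F
Why: Boron-to-iodine ipso exchange at the BF3-activated trivalent iodine centre is regiospecific, so the aryl(mesityl)iodonium salt should form without attack at the activated ring C–H positions, and the NaOTf wash installs the triflate counter-ion.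

Step 5
Reactants: 6 (3S)-3-[2-bromo-4,6-bis(benzyloxy)phenyl]-3-(4-benzyloxy-3-methoxyphenyl)propanal; 8 [3,5-bis(benzyloxy)phenyl](2,4,6-trimethylphenyl)iodonium trifluoromethanesulfonate
Product: 9 (2S,3S)-3-[2-bromo-4,6-bis(benzyloxy)phenyl]-2-[3,5-bis(benzyloxy)phenyl]-3-(4-benzyloxy-3-methoxyphenyl)propanal
Conditions: CuBr (10 mol%), 5-benzyl-2-tert-butyl-3-methylimidazolidin-4-one·Cl3CCO2H (antipode for Re-face arylation, 10 mol%), NaHCO3, toluene/Et2O 2:1, 23 °C
Reagents that add atoms: none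
Why: In this enamine/copper dual-catalytic α-arylation of an aldehyde with a diaryliodonium salt, the E-enamine of 6 should be arylated on the Re face of C2 by the aryl species of trivalent copper generated from CuBr and 8 (the mesityl group stays on iodine), so that the 2S centre is set by the amine catalyst over the existing 3S centre, and the α-branched product no longer forms an enamine readily and should not epimerise in the bicarbonate medium.

Step 6
Reactants: 9 (2S,3S)-3-[2-bromo-4,6-bis(benzyloxy)phenyl]-2-[3,5-bis(benzyloxy)phenyl]-3-(4-benzyloxy-3-methoxyphenyl)propanal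
Product: 10 (3R,4S)-4-[2-bromo-4,6-bis(benzyloxy)phenyl]-3-[3,5-bis(benzyloxy)phenyl]-4-(4-benzyloxy-3-methoxyphenyl)but-1-yne
Conditions: TMSCHN2, n-BuLi, THF, −78 °C; add 9, −78 °C to 0 °C; then H2O
Reagents that add atoms: (trimethylsilyl)diazomethane C[Si](C)(C)C=[N+]=[N-]
Why: In this Colvin homologation the preformed lithiated diazo reagent should add to the aldehyde at −78 °C faster than it enolises it (carbonate/methanol conditions would epimerise the α-aryl aldehyde), Peterson-type loss of silanolate and then of N2 gives an alkylidene carbene whose 1,2-hydride shift delivers the alkyne with the propargylic centre intact, and no free n-BuLi remains to attack the aryl bromide.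

Step 7
Reactants: 11 4-iodo-2-methoxyphenol
Product: 12 1-(benzyloxy)-4-iodo-2-methoxybenzene
Conditions: BnBr, K2CO3, acetone, 56 °C
Reagents that add atoms: benzyl bromide BrCc1ccccc1
Why: Williamson etherification of the phenoxide with a benzylic bromide is fast and O-selective under these conditions.

Step 8
Reactants: 10 (3R,4S)-4-[2-bromo-4,6-bis(benzyloxy)phenyl]-3-[3,5-bis(benzyloxy)phenyl]-4-(4-benzyloxy-3-methoxyphenyl)but-1-yne; 12 1-(benzyloxy)-4-iodo-2-methoxybenzene
Product: 13 (3S,4S)-4-[2-bromo-4,6-bis(benzyloxy)phenyl]-3-[3,5-bis(benzyloxy)phenyl]-1,4-bis(4-benzyloxy-3-methoxyphenyl)but-1-yne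
Conditions: PdCl2(PPh3)2 (3 mol%), CuI (6 mol%), Et3N, THF, 23 °C
Reagents that add atoms: none
Why: Sonogashira coupling at room temperature should occur only at the aryl iodide of 12, because oxidative addition to the hindered aryl bromide of 10 is far slower, and the amine base is too weak to epimerise the propargylic centre or isomerise the alkyne to an allene.

Step 9
Reactants: 13 (3S,4S)-4-[2-bromo-4,6-bis(benzyloxy)phenyl]-3-[3,5-bis(benzyloxy)phenyl]-1,4-bis(4-benzyloxy-3-methoxyphenyl)but-1-yne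
Product: 14 (1E,2S,3S)-4,6-bis(benzyloxy)-3-(4-benzyloxy-3-methoxyphenyl)-1-[(4-benzyloxy-3-methoxyphenyl)methylidene]-2-[3,5-bis(benzyloxy)phenyl]-2,3-dihydro-1H-indene (gnetulin hexabenzyl ether)
Conditions: Pd(OAc)2 (10 mol%), PPh3 (20 mol%), HCO2Na (3 equiv), DMF, 80 °C
Reagents that add atoms: none
Why: Zerovalent palladium formed in situ from Pd(OAc)2 and PPh3 inserts into the C7a–Br bond, the resulting aryl bromide complex of divalent palladium adds syn across the tethered alkyne to form C7a–C1 and an exocyclic vinylpalladium with no β-hydrogen, and bromide/formate exchange, loss of CO2 and C–H reductive elimination with retention release the alkene and zerovalent palladium. The closest known reaction type is the formate-terminated (reductive Heck) cyclisation of 2-haloaryl alkynes to (E)-1-benzylideneindanes. The one ring closed (C1–C2–C3–C3a–C7a) forms in the 5-exo-dig mode, the aryl cap on the alkyne and the strain of an endocyclic vinylpalladium disfavouring 6-endo-dig closure. No stereocentre is created; C2 and C3 are untouched, and the E geometry follows from syn-carbopalladation (palladium cis to C7a) and stereoretentive hydride delivery, which leaves the guaiacyl group trans to C7a. The step needs cyclisation to outrun direct formate reduction of the aryl–palladium bromide and needs the vinylpalladium geometry to hold; the short two-carbon tether makes insertion fast, the bromide is meta to both ring-A oxygens so oxidative addition is not retarded, and excess formate traps the vinylpalladium before it can isomerise.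

Step 10
Reactants: 14 gnetulin hexabenzyl ether
Product: 15 gnetulin, (1E,2S,3S)-2-(3,5-dihydroxyphenyl)-3-(4-hydroxy-3-methoxyphenyl)-1-[(4-hydroxy-3-methoxyphenyl)methylidene]-2,3-dihydro-1H-indene-4,6-diol
Conditions: BCl3 (excess), pentamethylbenzene (excess), CH2Cl2, −78 °C; then MeOH, −78 °C to rt
Reagents that add atoms: none
Why: BCl3 activates each benzyl ether oxygen and the released benzyl cation is captured irreversibly by pentamethylbenzene (Friedel–Crafts scavenging), so at −78 °C all six benzyl ethers should be cleaved without C-benzylation of the phenol rings, loss of the two methyl ethers or protonation of the electron-rich E-benzylidene.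

**Compound list**

1 | 1-bromo-3,5-bis(benzyloxy)benzene | Brc1cc(OCc2ccccc2)cc(OCc2ccccc2)c1 | starting material
2 | N-{[2-bromo-4,6-bis(benzyloxy)phenyl]methylidene}-N-methylmethanaminium chloride | C[N+](C)=Cc1c(Br)cc(OCc2ccccc2)cc1OCc1ccccc1.[Cl-] | intermediate
3 | 2-bromo-4,6-bis(benzyloxy)benzaldehyde | O=Cc1c(Br)cc(OCc2ccccc2)cc1OCc1ccccc1 | intermediate
4 | (2E)-3-[2-bromo-4,6-bis(benzyloxy)phenyl]prop-2-enal | O=C/C=C/c1c(Br)cc(OCc2ccccc2)cc1OCc1ccccc1 | intermediate
5 | (4-benzyloxy-3-methoxyphenyl)boronic acid | OB(O)c1ccc(OCc2ccccc2)c(OC)c1 | starting material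
6 | (3S)-3-[2-bromo-4,6-bis(benzyloxy)phenyl]-3-(4-benzyloxy-3-methoxyphenyl)propanal | Brc1cc(OCc2ccccc2)cc(OCc2ccccc2)c1[C@H](c1ccc(OCc2ccccc2)c(OC)c1)CC=O | intermediate
7 | [3,5-bis(benzyloxy)phenyl]boronic acid | OB(O)c1cc(OCc2ccccc2)cc(OCc2ccccc2)c1 | starting material
8 | [3,5-bis(benzyloxy)phenyl](2,4,6-trimethylphenyl)iodonium trifluoromethanesulfonate | Cc1cc(C)c([I+]c2cc(OCc3ccccc3)cc(OCc3ccccc3)c2)c(C)c1.[O-]S(=O)(=O)C(F)(F)F | intermediate
9 | (2S,3S)-3-[2-bromo-4,6-bis(benzyloxy)phenyl]-2-[3,5-bis(benzyloxy)phenyl]-3-(4-benzyloxy-3-methoxyphenyl)propanal | Brc1cc(OCc2ccccc2)cc(OCc2ccccc2)c1[C@H](c1ccc(OCc2ccccc2)c(OC)c1)[C@H](C=O)c1cc(OCc2ccccc2)cc(OCc2ccccc2)c1 | intermediate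
10 | (3R,4S)-4-[2-bromo-4,6-bis(benzyloxy)phenyl]-3-[3,5-bis(benzyloxy)phenyl]-4-(4-benzyloxy-3-methoxyphenyl)but-1-yne | Brc1cc(OCc2ccccc2)cc(OCc2ccccc2)c1[C@H](c1ccc(OCc2ccccc2)c(OC)c1)[C@H](C#C)c1cc(OCc2ccccc2)cc(OCc2ccccc2)c1 | intermediate
11 | 4-iodo-2-methoxyphenol | COc1cc(I)ccc1O | starting material
12 | 1-(benzyloxy)-4-iodo-2-methoxybenzene | COc1cc(I)ccc1OCc1ccccc1 | intermediate
13 | (3S,4S)-4-[2-bromo-4,6-bis(benzyloxy)phenyl]-3-[3,5-bis(benzyloxy)phenyl]-1,4-bis(4-benzyloxy-3-methoxyphenyl)but-1-yne | Brc1cc(OCc2ccccc2)cc(OCc2ccccc2)c1[C@H](c1ccc(OCc2ccccc2)c(OC)c1)[C@H](C#Cc1ccc(OCc2ccccc2)c(OC)c1)c1cc(OCc2ccccc2)cc(OCc2ccccc2)c1 | intermediate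
14 | gnetulin hexabenzyl ether, (1E,2S,3S)-4,6-bis(benzyloxy)-3-(4-benzyloxy-3-methoxyphenyl)-1-[(4-benzyloxy-3-methoxyphenyl)methylidene]-2-[3,5-bis(benzyloxy)phenyl]-2,3-dihydro-1H-indene | COc1cc(/C=C2/c3cc(OCc4ccccc4)cc(OCc4ccccc4)c3[C@H](c3ccc(OCc4ccccc4)c(OC)c3)[C@H]2c2cc(OCc4ccccc4)cc(OCc4ccccc4)c2)ccc1OCc1ccccc1 | intermediate
15 | gnetulin, (1E,2S,3S)-2-(3,5-dihydroxyphenyl)-3-(4-hydroxy-3-methoxyphenyl)-1-[(4-hydroxy-3-methoxyphenyl)methylidene]-2,3-dihydro-1H-indene-4,6-diol | COc1cc(/C=C2/c3cc(O)cc(O)c3[C@H](c3ccc(O)c(OC)c3)[C@H]2c2cc(O)cc(O)c2)ccc1O | target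

Total step count: 10
Longest linear sequence: 8 steps (steps 1, 2, 3, 5, 6, 8, 9, 10)

**Steps most likely to fail**

Step 5. Enamine formation from the congested β,β-diaryl aldehyde may be slow, facial selectivity at C2 may erode when catalyst control opposes the C3 centre, and the product may epimerise over a long reaction. The fallback sets out from 6 and comes back at 9. It replaces enamine catalysis by the known copper/bis(oxazoline)-catalysed enantioselective arylation of an N-acyl oxazolidinone silyl ketene aminal with a diaryliodonium salt. Aldehyde 6 is oxidised (NaClO2, NaH2PO4, 2-methyl-2-butene, t-BuOH/H2O) to (3S)-3-[2-bromo-4,6-bis(benzyloxy)phenyl]-3-(4-benzyloxy-3-methoxyphenyl)propanoic acid F1. Acylation through the pivaloyl mixed anhydride (PivCl, Et3N; oxazolidin-2-one, LiCl) gives 3-[(3S)-3-[2-bromo-4,6-bis(benzyloxy)phenyl]-3-(4-benzyloxy-3-methoxyphenyl)propanoyl]-1,3-oxazolidin-2-one F2. Soft enolisation (TMSOTf, Et3N, CH2Cl2) gives the Z silyl ketene aminal 3-[(1Z,3S)-3-[2-bromo-4,6-bis(benzyloxy)phenyl]-3-(4-benzyloxy-3-methoxyphenyl)-1-(trimethylsilyloxy)prop-1-en-1-yl]-1,3-oxazolidin-2-one F3. With 8, Cu(OTf)2 and a chiral Ph-BOX ligand this should give 3-[(2S,3S)-3-[2-bromo-4,6-bis(benzyloxy)phenyl]-2-[3,5-bis(benzyloxy)phenyl]-3-(4-benzyloxy-3-methoxyphenyl)propanoyl]-1,3-oxazolidin-2-one F4, which is far less prone to epimerisation than an aldehyde. LiBH4 then releases (2S,3S)-3-[2-bromo-4,6-bis(benzyloxy)phenyl]-2-[3,5-bis(benzyloxy)phenyl]-3-(4-benzyloxy-3-methoxyphenyl)propan-1-ol F5, and buffered Dess–Martin oxidation gives 9 immediately before step 6.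

Step 6. Enolisation of the α-aryl aldehyde may compete with carbonyl addition (epimerisation at the future C2), or addition to the hindered carbonyl may be sluggish. The fallback sets out from 9 and comes back at 13. Base-free Ramirez olefination (CBr4, PPh3, Zn, CH2Cl2, 0 °C) gives (3R,4S)-4-[2-bromo-4,6-bis(benzyloxy)phenyl]-3-[3,5-bis(benzyloxy)phenyl]-4-(4-benzyloxy-3-methoxyphenyl)-1,1-dibromobut-1-ene F6, whose stereocentre is no longer α to a carbonyl. DBU in DMSO at rt removes HBr to give (3S,4S)-1-bromo-4-[2-bromo-4,6-bis(benzyloxy)phenyl]-3-[3,5-bis(benzyloxy)phenyl]-4-(4-benzyloxy-3-methoxyphenyl)but-1-yne F7. Suzuki–Miyaura coupling of F7 with boronic acid 5 (Pd(PPh3)4, K2CO3, THF/H2O, 40 °C), in which the alkynyl bromide reacts far faster than the hindered aryl bromide, gives 13 directly, so steps 7 and 8 are not needed.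

Step 9. Formate may reduce the aryl–palladium bromide before insertion (hydrodebromination), or the vinylpalladium may equilibrate its geometry before hydride capture. The fallback sets out from 10 and comes back at 14. It closes the same bond by a Mizoroki–Heck reaction on an E-styrene with no hydride source present; syn-insertion and syn-β-hydride elimination of the single C1–H should carry the E geometry of the alkene into the benzylidene. Alkyne 10 is hydroborated (pinacolborane, Cp2Zr(H)Cl cat., CH2Cl2, rt) to 2-[(1E,3S,4S)-4-[2-bromo-4,6-bis(benzyloxy)phenyl]-3-[3,5-bis(benzyloxy)phenyl]-4-(4-benzyloxy-3-methoxyphenyl)but-1-en-1-yl]-4,4,5,5-tetramethyl-1,3,2-dioxaborolane F8. Suzuki–Miyaura coupling with iodide 12 (Pd(PPh3)4, aq. K2CO3, THF, 50 °C) gives (1E,3S,4S)-4-[2-bromo-4,6-bis(benzyloxy)phenyl]-3-[3,5-bis(benzyloxy)phenyl]-1,4-bis(4-benzyloxy-3-methoxyphenyl)but-1-ene F9. Pd(OAc)2, PPh3, Ag2CO3, MeCN, 80 °C should then close the ring 5-exo-trig to 14, the silver salt suppressing re-addition of palladium hydride and migration of the double bond into the ring.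

**Further compounds**

F1 | step 5 | (3S)-3-[2-bromo-4,6-bis(benzyloxy)phenyl]-3-(4-benzyloxy-3-methoxyphenyl)propanoic acid | Brc1cc(OCc2ccccc2)cc(OCc2ccccc2)c1[C@H](c1ccc(OCc2ccccc2)c(OC)c1)CC(=O)O
F2 | step 5 | 3-[(3S)-3-[2-bromo-4,6-bis(benzyloxy)phenyl]-3-(4-benzyloxy-3-methoxyphenyl)propanoyl]-1,3-oxazolidin-2-one | Brc1cc(OCc2ccccc2)cc(OCc2ccccc2)c1[C@H](c1ccc(OCc2ccccc2)c(OC)c1)CC(=O)N1CCOC1=O
F3 | step 5 | 3-[(1Z,3S)-3-[2-bromo-4,6-bis(benzyloxy)phenyl]-3-(4-benzyloxy-3-methoxyphenyl)-1-(trimethylsilyloxy)prop-1-en-1-yl]-1,3-oxazolidin-2-one | Brc1cc(OCc2ccccc2)cc(OCc2ccccc2)c1[C@H](c1ccc(OCc2ccccc2)c(OC)c1)/C=C(\O[Si](C)(C)C)N1CCOC1=O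
F4 | step 5 | 3-[(2S,3S)-3-[2-bromo-4,6-bis(benzyloxy)phenyl]-2-[3,5-bis(benzyloxy)phenyl]-3-(4-benzyloxy-3-methoxyphenyl)propanoyl]-1,3-oxazolidin-2-one | Brc1cc(OCc2ccccc2)cc(OCc2ccccc2)c1[C@H](c1ccc(OCc2ccccc2)c(OC)c1)[C@H](C(=O)N1CCOC1=O)c1cc(OCc2ccccc2)cc(OCc2ccccc2)c1
F5 | step 5 | (2S,3S)-3-[2-bromo-4,6-bis(benzyloxy)phenyl]-2-[3,5-bis(benzyloxy)phenyl]-3-(4-benzyloxy-3-methoxyphenyl)propan-1-ol | Brc1cc(OCc2ccccc2)cc(OCc2ccccc2)c1[C@H](c1ccc(OCc2ccccc2)c(OC)c1)[C@H](CO)c1cc(OCc2ccccc2)cc(OCc2ccccc2)c1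
F6 | step 6 | (3R,4S)-4-[2-bromo-4,6-bis(benzyloxy)phenyl]-3-[3,5-bis(benzyloxy)phenyl]-4-(4-benzyloxy-3-methoxyphenyl)-1,1-dibromobut-1-ene | Brc1cc(OCc2ccccc2)cc(OCc2ccccc2)c1[C@H](c1ccc(OCc2ccccc2)c(OC)c1)[C@H](C=C(Br)Br)c1cc(OCc2ccccc2)cc(OCc2ccccc2)c1
F7 | step 6 | (3S,4S)-1-bromo-4-[2-bromo-4,6-bis(benzyloxy)phenyl]-3-[3,5-bis(benzyloxy)phenyl]-4-(4-benzyloxy-3-methoxyphenyl)but-1-yne | Brc1cc(OCc2ccccc2)cc(OCc2ccccc2)c1[C@H](c1ccc(OCc2ccccc2)c(OC)c1)[C@H](C#CBr)c1cc(OCc2ccccc2)cc(OCc2ccccc2)c1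
F8 | step 9 | 2-[(1E,3S,4S)-4-[2-bromo-4,6-bis(benzyloxy)phenyl]-3-[3,5-bis(benzyloxy)phenyl]-4-(4-benzyloxy-3-methoxyphenyl)but-1-en-1-yl]-4,4,5,5-tetramethyl-1,3,2-dioxaborolane | Brc1cc(OCc2ccccc2)cc(OCc2ccccc2)c1[C@H](c1ccc(OCc2ccccc2)c(OC)c1)[C@H](/C=C/B1OC(C)(C)C(C)(C)O1)c1cc(OCc2ccccc2)cc(OCc2ccccc2)c1
F9 | step 9 | (1E,3S,4S)-4-[2-bromo-4,6-bis(benzyloxy)phenyl]-3-[3,5-bis(benzyloxy)phenyl]-1,4-bis(4-benzyloxy-3-methoxyphenyl)but-1-ene | Brc1cc(OCc2ccccc2)cc(OCc2ccccc2)c1[C@H](c1ccc(OCc2ccccc2)c(OC)c1)[C@H](/C=C/c1ccc(OCc2ccccc2)c(OC)c1)c1cc(OCc2ccccc2)cc(OCc2ccccc2)c1
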